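The ratio that matters here is target gained per solid substrate lost: between 25.0 s and 60.0 s the midnight run lost 36 percentage points of solid and gained 18 points of target, so s = 49.0%, the target share: target gained per solid substrate lost.

| setting | midnight | alpha | zeta | theta | gamma |
|---|---|---|---|---|---|
| solid substrate | 20 mM | 20 mM | 20 mM | 20 mM | 20 mM |
| reagent | 39 mM | 26.0 mM | 26.0 mM | 26.0 mM | 26.0 mM |
| temperature | 40 °C | 40 °C | 20 °C | 0 °C | −20 °C |
| remark | run made earlier |  |  |  |  |
| time |  | 5.0 min | 5.0 min | 5.0 min | 5.0 min |

- midnight (time / s: target / %, solid substrate / %): 10.0: 0.2, 86.8; 12.0: 2.6, 83.5; 25.0: 8.9, 68.9; 60.0: 26.4, 33.2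

(readings scatter by 1 percentage point)

- as a solid, counted per litre of solution: solid substrate
- at the start none of the solid substrate is in solution
- what has only dissolved of solid substrate counts as not reacted
- the earlier runs do not show what temperature does; that part of a forecast is a guess

- the best flask by amount of target, in percent of the solid substrate charged; "all alike" if 1.5 percentage points covers them all (alpha / zeta / theta / gamma / all alike)
- amount of target at the end, in percent of the solid substrate charged, alpha
- amount of target at the end, in percent of the solid substrate charged, zeta
- amount of target at the end, in percent of the solid substrate charged, theta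
- amount of target at the end, in percent of the solid substrate charged, gamma

The end amount of target is y = s·c, where c is the part of the charge that has reacted. In alpha the solid substrate is the limiting reagent. The midnight solid stood at 33.2% after 60.0 s, and alpha runs 5.0 min, so c is taken as close to one, and the bracket is a bracket on s.

Above, supposing that the share holds and the smaller reagent charge costs nothing:

y ≤ 49.0%

Below: the share over the whole midnight run, which counts dissolved, unreacted material as lost, is 39.5%. The odds of target against the rest are then scaled with reagent by 0.667.

y ≥ 30.3%

Tightened: the same scaling applied to s, the later share.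

y ≈ 39.1%

The earlier runs show nothing of temperature, so this reckoning gives no number for the colder flasks: cooling may lower c, and what it does to s is open.

The forecast puts alpha at 38%, inside the bracket , zeta at 29%, theta at 13%, gamma at 4%, and names alpha best: “Warmest should win”.

The flasks give alpha 37.9%, inside the bracket, zeta 45.7%, theta 29.0% and gamma 8.40%; the best is zeta.

    starting material → side product A (k = 0.0224 s⁻¹, Ea = 77.0 kJ mol⁻¹)
    solid substrate ⇌ starting material, rate k2*(cs2 - [starting material]) while solid is left; crystals form when [starting material] > cs2 (solubility = 13.0 mM, k = 0.0214 s⁻¹)
    2 starting material → side product B (k = 1.43 M⁻¹ s⁻¹, Ea = 61.0 kJ mol⁻¹)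
    starting material + reagent → target (k = 0.869 M⁻¹ s⁻¹, Ea = 41.0 kJ mol⁻¹)
    (constants at 40 °C)

Taking s now as target over target plus both side products, alpha ends at 37.9%. Zeta ends at 49.4%, higher than alpha, with c = 92.6%, and theta's share is 61.4%. The neighbour is gamma's charge run at 5 °C, between theta and zeta in temperature, with c = 61.6%. With s = 49.0%, near zeta's share, as the lower share and theta's as the upper, y = s·c puts its target between 30.2% and 37.8%, and it holds 35.5%.

The earlier runs and the new flask were computed for substances that don't exist, and the scatter is random.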